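Everything rests on disconnecting ring C across C1'–C6' and C4'–C5'. Its pattern (bridge carbon on C1', OMe on C2', H on C3', OH on C4', butyryl on C5', oxygen on C6') is exactly what a 4-substituted 1,3-dimethoxy-1-silyloxy diene and a 1-alkoxy-1-yn-3-one deliver, so one Diels–Alder cycloaddition with loss of methanol builds the fully substituted ring C with its butyryl group flanked by two oxygens. The diene is the trimethylsilyl ketene acetal of a 3-methoxypent-2-enoate whose C5 carries ring B as its tribenzyl ether; it is reached without any benzylic halide. Dealkylation, butyrylation of ring B and a formaldehyde bridge to the ring A triketone complete the target.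

Key step: step 6

Remark: the target has no stereocentre and is drawn as one enol tautomer of ring A, the route giving the tautomeric mixture this drawing stands for; 1, 9 (as hexane solution), 10, 17 and 20 are taken as purchasable.

Step 1
Reactants: 1 1,3,5-tris(benzyloxy)benzene; 2 but-3-en-2-one (methyl vinyl ketone)
Product: 3 4-[2,4,6-tris(benzyloxy)phenyl]butan-2-one
Conditions: 1 (1.5 equiv), AuCl3 (2 mol %), MeCN, 20 °C
Reagents that add atoms: none
Why: Friedel–Crafts-type conjugate addition (hydroarylation) of the strongly nucleophilic 1,3,5-trialkoxybenzene to the enone under mild Lewis-acid catalysis; the three free ring positions are equivalent and the excess of 1 should hold back a second alkylation.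

Step 2
Reactants: 3 4-[2,4,6-tris(benzyloxy)phenyl]butan-2-one
Product: 4 methyl 3-oxo-5-[2,4,6-tris(benzyloxy)phenyl]pentanoate
Conditions: NaH (2.5 equiv), (MeO)2CO, THF, 65 °C; then 1 M HCl, 0 °C
Reagents that add atoms: dimethyl carbonate, COC(=O)OC
Why: Claisen-type methoxycarbonylation of a methyl ketone, which should go at the methyl terminus because only that product is drained off as the stabilised β-keto ester enolate; the benzyl ethers are inert to NaH.

Step 3
Reactants: 4 methyl 3-oxo-5-[2,4,6-tris(benzyloxy)phenyl]pentanoate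
Product: 6 methyl (E)-3-methoxy-5-[2,4,6-tris(benzyloxy)phenyl]pent-2-enoate, via dimethyl ketal 5 (not isolated)
Conditions: HC(OMe)3, H2SO4 (cat.), MeOH, 20 → 60 °C
Reagents that add atoms: trimethyl orthoformate, COC(OC)OC
Why: Acid-catalysed ketalisation with the orthoester followed by loss of methanol should give the conjugated enol ether, the E isomer (OMe trans to the ester) being the thermodynamic one, as in the standard preparation of methyl 3-methoxybut-2-enoate from methyl acetoacetate.

Step 4
Reactants: 6 methyl (E)-3-methoxy-5-[2,4,6-tris(benzyloxy)phenyl]pent-2-enoate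
Product: 8 {[(1Z,3Z)-1,3-dimethoxy-5-[2,4,6-tris(benzyloxy)phenyl]penta-1,3-dien-1-yl]oxy}trimethylsilane (trimethylsilyl ketene acetal of 6), via lithium dienolate 7 (not isolated)
Conditions: LDA, THF, −78 °C; Me3SiCl, −78 → 0 °C; pentane, filtration
Reagents that add atoms: chlorotrimethylsilane, C[Si](C)(C)Cl
Why: Kinetic γ-deprotonation of the (E)-β-methoxy enoate at C4 and O-silylation of the dienolate, the standard preparation of Brassard-type dienes; the arylmethyl group should settle trans to C2 on the new C3=C4 bond, so the diene can reach its s-cis form.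

Step 5
Reactants: 9 ethoxyacetylene (ethoxyethyne); 10 N-methoxy-N-methylbutanamide
Product: 12 1-ethoxyhex-1-yn-3-one, via lithium ethoxyacetylide 11 (not isolated)
Conditions: 9, n-BuLi, THF, −78 °C; then 10, −78 → 0 °C; cold aq. NH4Cl
Reagents that add atoms: none
Why: Weinreb ketone synthesis, in which the lithium acetylide adds once and the chelated tetrahedral adduct survives until the cold, nearly neutral quench, which also spares the acid-sensitive ynol ether.

Step 6
Reactants: 8 trimethylsilyl ketene acetal diene; 12 1-ethoxyhex-1-yn-3-one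
Product: 15 1-{2-ethoxy-6-hydroxy-4-methoxy-3-[2,4,6-tris(benzyloxy)benzyl]phenyl}butan-1-one, via cyclohexadiene cycloadduct 13 (not isolated), via aryl trimethylsilyl ether 14 (not isolated)
Conditions: 12 (2.5 equiv), toluene, 70 °C; then 1 M HCl, THF, 20 °C
Reagents that add atoms: none
Why: The ketene acetal polarises diene 8 so that its substituted terminus C4 (future C1') is the nucleophilic end; it bonds to the ethoxy-bearing β-carbon of ynone 12 (future C6') while the acetal carbon (future C4') bonds to the α-carbon (future C5'), in a concerted but strongly asynchronous [4+2] cycloaddition whose stepwise limit is a vinylogous Mukaiyama–Michael addition followed by 6-exo-trig closure of the allenolate onto the oxocarbenium ion. The closest known reaction type is the Diels–Alder/aromatisation of Brassard-type 1,3-dimethoxy-1-silyloxy dienes with acetylenic ketones and esters, which places the acyl group next to the new phenol. Ring C closes as the six-membered ring of this intermolecular [4+2] process; cycloadduct 13 should aromatise by 1,4-loss of methanol to silyl ether 14, which dilute acid hydrolyses to phenol 15. No lasting stereocentre is created, since both sp3 centres of 13 become aromatic carbons. The step needs regioselectivity only, and the matched polarity of the partners secures it: the donor end of the diene attacks the β-carbon as nucleophiles do with β-alkoxy enones and ynones, which puts butyryl between the two oxygenated carbons C4' and C6'. The ynone is used in excess and the bath kept at 70 °C, below the temperature at which ethyl alkynyl ethers lose ethene.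

Step 7
Reactants: 15 1-{2-ethoxy-6-hydroxy-4-methoxy-3-[2,4,6-tris(benzyloxy)benzyl]phenyl}butan-1-one
Product: 16 1-[2,6-dihydroxy-4-methoxy-3-(2,4,6-trihydroxybenzyl)phenyl]butan-1-one
Conditions: BCl3 (8 equiv), C6HMe5 (8 equiv), CH2Cl2, −78 → 20 °C; then H2O
Reagents that add atoms: none
Why: Lewis-acid ether cleavage in which BCl3, with pentamethylbenzene as a non-basic scavenger for benzyl cations, should remove the three aryl benzyl ethers at low temperature and on warming cleave the ethyl ether at C6', whose oxygen sits ortho to the butyryl carbonyl and is activated by chelation, whereas the C2' methyl ether, para to the carbonyl, is not.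

Step 8
Reactants: 16 1-[2,6-dihydroxy-4-methoxy-3-(2,4,6-trihydroxybenzyl)phenyl]butan-1-one; 17 butanenitrile
Product: 19 1-[3-(3-butanoyl-2,4,6-trihydroxybenzyl)-2,6-dihydroxy-4-methoxyphenyl]butan-1-one, via ketiminium chloride 18 (not isolated)
Conditions: 17, ZnCl2 (20 mol %), HCl (g), Et2O, 0 °C; then H2O, 100 °C
Reagents that add atoms: water, O
Why: Houben–Hoesch acylation, which needs a free phloroglucinol ring, so ring B should be acylated once at one of its two equivalent free positions (the ketiminium salt shuts down a second attack) while ring C is deactivated by its own butyryl group.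

Step 9
Reactants: 20 1-(2,4,6-trihydroxyphenyl)butan-1-one
Product: 22 2-butanoyl-3,5-dihydroxy-4,4-dimethylcyclohexa-2,5-dien-1-one (butyrylfilicinic acid), via C-methyl phenol 21 (not isolated)
Conditions: NaOMe (3 equiv), MeI (2.2 equiv), MeOH, 0 → 20 °C; then 1 M HCl
Reagents that add atoms: iodomethane, CI
Why: Twofold C-methylation of the phloroglucinol phenolate with MeI, the second alkylation at the same carbon dearomatising the ring to the gem-dimethyl triketone, which is the classical entry to acylfilicinic acids.

Step 10
Reactants: 19 1-[3-(3-butanoyl-2,4,6-trihydroxybenzyl)-2,6-dihydroxy-4-methoxyphenyl]butan-1-one; 22 butyrylfilicinic acid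
Product: 24 2-butanoyl-6-{[3-butanoyl-5-(3-butanoyl-2,4-dihydroxy-6-methoxybenzyl)-2,4,6-trihydroxyphenyl]methyl}-3,5-dihydroxy-4,4-dimethylcyclohexa-2,5-dien-1-one (CNP0178590.0), via methylidene triketone 23 (not isolated)
Conditions: 22 (2 equiv), 37% aq. CH2O (1.2 equiv), 1% aq. KOH, 0 → 20 °C; then 1 M HCl
Reagents that add atoms: formaldehyde, C=O
Why: Methylene bridging of two phloroglucinol-type units with formaldehyde in dilute alkali (Knoevenagel condensation on the triketone, then Michael addition of the ring B phenolate through C1), in which ring B should win over the free C3' of ring C because its 2-OH, para to the butyryl group and not chelated, is the most acidic phenol, and the excess of 22 limits homo-coupling of 19.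

Compound list
1 | 1,3,5-tris(benzyloxy)benzene | C(Oc1cc(OCc2ccccc2)cc(OCc3ccccc3)c1)c4ccccc4 | starting material
2 | but-3-en-2-one | CC(=O)C=C | starting material
3 | 4-[2,4,6-tris(benzyloxy)phenyl]butan-2-one | CC(=O)CCc1c(OCc2ccccc2)cc(OCc3ccccc3)cc1OCc4ccccc4 | intermediate
4 | methyl 3-oxo-5-[2,4,6-tris(benzyloxy)phenyl]pentanoate | COC(=O)CC(=O)CCc1c(OCc2ccccc2)cc(OCc3ccccc3)cc1OCc4ccccc4 | intermediate
5 | methyl 3,3-dimethoxy-5-[2,4,6-tris(benzyloxy)phenyl]pentanoate (not isolated) | COC(=O)CC(OC)(OC)CCc1c(OCc2ccccc2)cc(OCc3ccccc3)cc1OCc4ccccc4 | intermediate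
6 | methyl (E)-3-methoxy-5-[2,4,6-tris(benzyloxy)phenyl]pent-2-enoate | COC(=O)/C=C(\CCc1c(OCc2ccccc2)cc(OCc3ccccc3)cc1OCc4ccccc4)OC | intermediate
7 | lithium dienolate of 6 (not isolated) | [Li+].CO/C([O-])=C/C(OC)=C/Cc1c(OCc2ccccc2)cc(OCc3ccccc3)cc1OCc4ccccc4 | intermediate
8 | {[(1Z,3Z)-1,3-dimethoxy-5-[2,4,6-tris(benzyloxy)phenyl]penta-1,3-dien-1-yl]oxy}trimethylsilane | CO/C(O[Si](C)(C)C)=C/C(OC)=C/Cc1c(OCc2ccccc2)cc(OCc3ccccc3)cc1OCc4ccccc4 | intermediate
9 | ethoxyacetylene | CCOC#C | starting material
10 | N-methoxy-N-methylbutanamide | CCCC(=O)N(C)OC | starting material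
11 | lithium ethoxyacetylide (not isolated) | [Li+].[C-]#COCC | intermediate
12 | 1-ethoxyhex-1-yn-3-one | CCCC(=O)C#COCC | intermediate
13 | 1-{2-ethoxy-4,6-dimethoxy-6-(trimethylsilyloxy)-3-[2,4,6-tris(benzyloxy)benzyl]cyclohexa-1,4-dien-1-yl}butan-1-one, mixture of diastereomers (not isolated) | CCCC(=O)C1=C(OCC)C(Cc2c(OCc3ccccc3)cc(OCc4ccccc4)cc2OCc5ccccc5)C(OC)=CC1(OC)O[Si](C)(C)C | intermediate
14 | 1-{2-ethoxy-4-methoxy-6-(trimethylsilyloxy)-3-[2,4,6-tris(benzyloxy)benzyl]phenyl}butan-1-one (not isolated) | CCCC(=O)c1c(O[Si](C)(C)C)cc(OC)c(Cc2c(OCc3ccccc3)cc(OCc4ccccc4)cc2OCc5ccccc5)c1OCC | intermediate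
15 | 1-{2-ethoxy-6-hydroxy-4-methoxy-3-[2,4,6-tris(benzyloxy)benzyl]phenyl}butan-1-one | CCCC(=O)c1c(O)cc(OC)c(Cc2c(OCc3ccccc3)cc(OCc4ccccc4)cc2OCc5ccccc5)c1OCC | intermediate
16 | 1-[2,6-dihydroxy-4-methoxy-3-(2,4,6-trihydroxybenzyl)phenyl]butan-1-one | CCCC(=O)c1c(O)cc(OC)c(Cc2c(O)cc(O)cc2O)c1O | intermediate
17 | butanenitrile | CCCC#N | starting material
18 | ketiminium chloride of 19 (not isolated) | [Cl-].CCCC(=[NH2+])c1c(O)cc(O)c(Cc2c(OC)cc(O)c(C(=O)CCC)c2O)c1O | intermediate
19 | 1-[3-(3-butanoyl-2,4,6-trihydroxybenzyl)-2,6-dihydroxy-4-methoxyphenyl]butan-1-one | CCCC(=O)c1c(O)cc(O)c(Cc2c(OC)cc(O)c(C(=O)CCC)c2O)c1O | intermediate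
20 | 1-(2,4,6-trihydroxyphenyl)butan-1-one | CCCC(=O)c1c(O)cc(O)cc1O | starting material
21 | 1-(2,4,6-trihydroxy-3-methylphenyl)butan-1-one (not isolated) | CCCC(=O)c1c(O)cc(O)c(C)c1O | intermediate
22 | 2-butanoyl-3,5-dihydroxy-4,4-dimethylcyclohexa-2,5-dien-1-one | CCCC(=O)C1=C(O)C(C)(C)C(O)=CC1=O | intermediate
23 | 2-butanoyl-3-hydroxy-4,4-dimethyl-6-methylidenecyclohex-2-ene-1,5-dione (not isolated) | CCCC(=O)C1=C(O)C(C)(C)C(=O)C(=C)C1=O | intermediate
24 | 2-butanoyl-6-{[3-butanoyl-5-(3-butanoyl-2,4-dihydroxy-6-methoxybenzyl)-2,4,6-trihydroxyphenyl]methyl}-3,5-dihydroxy-4,4-dimethylcyclohexa-2,5-dien-1-one | CCCC(=O)C1=C(O)C(C)(C)C(O)=C(Cc2c(O)c(Cc3c(OC)cc(O)c(C(=O)CCC)c3O)c(O)c(C(=O)CCC)c2O)C1=O | target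

Total step count: 10
Longest linear sequence: 8 steps (steps 1, 2, 3, 4, 6, 7, 8 and 10, from 1 to 24)

Steps most likely to fail

Step 6. The push–pull ynone is a sluggish dienophile. Hydrolysis or desilylation of the diene, or thermal loss of ethene from the ynol ether, may outrun the cycloaddition. Fallback: ring C is taken from the aromatic pool instead of being built. 1-(2,4,6-Trihydroxyphenyl)butan-1-one 20 is O-methylated at its most acidic, non-chelated 4-hydroxyl (Me2SO4, K2CO3, acetone, 20 °C) to 1-(2,6-dihydroxy-4-methoxyphenyl)butan-1-one F1. F1 is then bridged to a second portion of 20, used in excess, with aqueous formaldehyde in dilute KOH. Both rings have two equivalent free positions, so the crossed product should be 19, where the route is rejoined. The price is a statistical separation; steps 1 to 8 are bypassed.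

Step 7. Once the C4' phenol holds the carbonyl as a boron chelate, cleavage of the C6' ethyl ether may stall. Benzyl cations set free may also alkylate ring B at carbon. Fallback from 15: hydrogenolysis (H2, Pd/C, EtOAc–MeOH, 20 °C) removes only the benzyl groups and should give 1-[2-ethoxy-6-hydroxy-4-methoxy-3-(2,4,6-trihydroxybenzyl)phenyl]butan-1-one F2. Friedel–Crafts acylation of F2 with butanoyl chloride and excess AlCl3 (PhNO2–CH2Cl2, 0 → 40 °C) then butyrylates ring B. The same chelating Lewis acid cleaves the ethyl ether ortho to the ring C ketone. The route is rejoined at 19, with steps 7 and 8 replaced.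

Step 10. The three-component bridging may suffer from homo-coupling of either partner, from attack through the free C3' of ring C, and from over-bridging. Fallback from 22: Mannich reaction with dimethylmethylideneammonium iodide (Eschenmoser's salt, MeCN, 20 °C) should give 2-butanoyl-6-[(dimethylamino)methyl]-3,5-dihydroxy-4,4-dimethylcyclohexa-2,5-dien-1-one F3. Warming F3 with 19 and NaHCO3 in dioxane at 60 °C expels dimethylamine. The electrophile 23 then arises from ring A only, free formaldehyde is absent, and the weak base ionises only ring B, whose C1 should trap 23 to give 24.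

Further compounds
F1 | step 6 | 1-(2,6-dihydroxy-4-methoxyphenyl)butan-1-one | CCCC(=O)c1c(O)cc(OC)cc1O
F2 | step 7 | 1-[2-ethoxy-6-hydroxy-4-methoxy-3-(2,4,6-trihydroxybenzyl)phenyl]butan-1-one | CCCC(=O)c1c(O)cc(OC)c(Cc2c(O)cc(O)cc2O)c1OCC
F3 | step 10 | 2-butanoyl-6-[(dimethylamino)methyl]-3,5-dihydroxy-4,4-dimethylcyclohexa-2,5-dien-1-one | CCCC(=O)C1=C(O)C(C)(C)C(O)=C(CN(C)C)C1=O
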